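**Retrosynthetic overview**

1. Target ⇐ C8 tiglate (Mitsunobu inversion) and C4 aroyl ester on a trans-fused hydroazulenone diol; the seven-membered ring is closed last by ring-closing metathesis (C6=C7).
2. Metathesis precursor ⇐ vinyl Grignard opening (through the Weinreb amide) of a bridged γ-lactone that carries C8 as its acyl carbon and holds the C3–O bond cis to it.
3. Bridged lactone ⇐ organophotoredox hydrolactonisation of a cyclopentene carboxylic acid (sets C3 and C3a); C4 carbinol ⇐ phosphoric-acid-catalysed methallylboration of a cyclopentene carbaldehyde.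
4. Cyclopentene carbaldehyde (five-membered ring, formed second) ⇐ ozonolysis and aldol condensation of a cyclohexene (six-membered ring, formed first and then cut open).
5. Cyclohexene with the quaternary centre C8a ⇐ enantioselective metal-free Diels–Alder reaction of methacrolein with 2-isopropylbutadiene (from 3-methylbut-1-yne and ethene).

Atom labels follow the hydroazulene core of the target: C8a (quaternary, methyl), C1, C2, C3 (carbinol, isopropyl), C3a (ring-fusion CH), C4 (aroyloxy), C5, C6 (methyl), C7, C8 (tigloyloxy).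

Assumption: the SMILES is taken as drawn, i.e. the (3S,3aS,4S,8R,8aS) enantiomer with an (E)-2-methylbut-2-enoyl (tigloyl) ester; the pinacol methallylboronate and 4-[(tert-butyldimethylsilyl)oxy]benzoic acid are taken as catalogue compounds.

**Route**

Step 1
Reactants: 1 3-methylbut-1-yne; 2 ethene
Product: 3 2-(propan-2-yl)buta-1,3-diene
Conditions: ethene (1 atm), (H2IMes)(PCy3)Cl2Ru=CHPh (second-generation Grubbs catalyst, 3 mol%), CH2Cl2, rt
Reagents that add atoms: none
Why: Ethene–alkyne cross enyne metathesis turns the terminal alkyne into the 2-substituted 1,3-diene with full atom economy and no stereochemical issue.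

Step 2
Reactants: 3 2-(propan-2-yl)buta-1,3-diene; 4 2-methylprop-2-enal (methacrolein)
Product: 5 (1S)-1-methyl-4-(propan-2-yl)cyclohex-3-ene-1-carbaldehyde
Conditions: oxazaborolidinium triflimide from (S)-α,α-diphenylprolinol, o-tolylboronic acid and HNTf2 (10 mol%), CH2Cl2, −78 °C
Reagents that add atoms: none
Why: Enantioselective Diels–Alder reaction in which the boron-bound s-trans enal is shielded on one face by a catalyst phenyl group, so the diene adds to the open face with "para" orientation and sets the quaternary centre C8a as the first stereocentre.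

Step 3
Reactants: 5 (1S)-1-methyl-4-(propan-2-yl)cyclohex-3-ene-1-carbaldehyde
Product: 7 methyl (1S)-1-methyl-4-(propan-2-yl)cyclohex-3-ene-1-carboxylate, via carboxylic acid 6 (not isolated)
Conditions: NaClO2, NaH2PO4, 2-methylbut-2-ene, t-BuOH/H2O, rt; then Me3SiCHN2, toluene/MeOH, 0 °C
Reagents that add atoms: sodium chlorite, [Na+].[O-]Cl=O; (trimethylsilyl)diazomethane, C[Si](C)(C)C=[N+]=[N-]
Why: Pinnick oxidation (hypochlorite scavenged, so the ring alkene survives) followed by diazoalkane O-methylation masks C8 as an ester without touching the quaternary stereocentre.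

Step 4
Reactants: 7 methyl (1S)-1-methyl-4-(propan-2-yl)cyclohex-3-ene-1-carboxylate
Product: 8 methyl (2S)-2,6-dimethyl-5-oxo-2-(2-oxoethyl)heptanoate
Conditions: O3, pyridine, CH2Cl2, −78 °C
Reagents that add atoms: ozone, [O-][O+]=O
Why: Ozonolysis of the only alkene (pyridine-promoted reductive variant) unmasks the C4 aldehyde and the C3 isopropyl ketone and leaves the stereocentre untouched.

Step 5
Reactants: 8 methyl (2S)-2,6-dimethyl-5-oxo-2-(2-oxoethyl)heptanoate
Product: 9 methyl (1S)-2-formyl-1-methyl-3-(propan-2-yl)cyclopent-2-ene-1-carboxylate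
Conditions: Bn2NH·CF3CO2H (30 mol%), toluene, 60 °C
Reagents that add atoms: none
Why: Amine-mediated intramolecular aldol condensation in which the enamine of the aldehyde (not the hindered ketone) is the nucleophile, so the five-membered ring closes C3a to C3 as the conjugated enal and no new stereocentre arises.

Step 6
Reactants: 9 methyl (1S)-2-formyl-1-methyl-3-(propan-2-yl)cyclopent-2-ene-1-carboxylate; 10 4,4,5,5-tetramethyl-2-(2-methylprop-2-en-1-yl)-1,3,2-dioxaborolane
Product: 11 methyl (1S)-2-[(1S)-1-hydroxy-3-methylbut-3-en-1-yl]-1-methyl-3-(propan-2-yl)cyclopent-2-ene-1-carboxylate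
Conditions: (S)-3,3'-bis(2,4,6-triisopropylphenyl)-1,1'-binaphthyl-2,2'-diyl hydrogen phosphate [(S)-TRIP, 10 mol%], 4 Å MS, toluene, −30 to 0 °C; aqueous work-up
Reagents that add atoms: none
Why: Chiral phosphoric acid-catalysed allylboration through a closed six-membered transition state, the (S)-acid directing the methallyl group to the Si face of the aldehyde and setting the C4 carbinol (S) under reagent control.

Step 7
Reactants: 11 methyl (1S)-2-[(1S)-1-hydroxy-3-methylbut-3-en-1-yl]-1-methyl-3-(propan-2-yl)cyclopent-2-ene-1-carboxylate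
Product: 12 (1S)-2-[(1S)-1-hydroxy-3-methylbut-3-en-1-yl]-1-methyl-3-(propan-2-yl)cyclopent-2-ene-1-carboxylic acid
Conditions: LiOH·H2O, THF/MeOH/H2O, 60 °C; then cold aq. HCl to pH 4, used at once
Reagents that add atoms: lithium hydroxide monohydrate, [Li+].[OH-].O
Why: Saponification of the hindered ester (which also re-opens any fused lactone formed with the C4 hydroxyl) frees the carboxylic acid needed as internal nucleophile and affects no stereocentre.

Step 8
Reactants: 12 (1S)-2-[(1S)-1-hydroxy-3-methylbut-3-en-1-yl]-1-methyl-3-(propan-2-yl)cyclopent-2-ene-1-carboxylic acid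
Product: 13 (1S,4S,7S)-7-[(1S)-1-hydroxy-3-methylbut-3-en-1-yl]-4-methyl-1-(propan-2-yl)-2-oxabicyclo[2.2.1]heptan-3-one
Conditions: 9-mesityl-10-methylacridinium tetrafluoroborate (5 mol%), PhSSPh (10 mol%), 1,2-dichloroethane, 450 nm LEDs, rt
Reagents that add atoms: none
Why: Proposed new method: the excited acridinium oxidises the tetrasubstituted ring alkene to a radical cation that is captured reversibly by the carboxylic acid, which can only close the five-membered lactone at C3 (the four-membered alternative at C3a is strained and reverts), so the C3–O bond is forced cis to C8, and the resulting tertiary C3a radical of the oxabicyclo[2.2.1]heptane takes a hydrogen atom from PhSH on the open lactone face (the ethano bridge shields the other), placing H cis to the lactone and the carbinol chain trans; the closest known reaction is the acridinium/thiol anti-Markovnikov hydroacyloxylation (hydrolactonisation) of alkenoic acids, not yet shown on a tetrasubstituted cyclic β,γ-unsaturated acid or used to set two stereocentres of a bridged lactone.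

Step 9
Reactants: 13 (1S,4S,7S)-7-[(1S)-1-hydroxy-3-methylbut-3-en-1-yl]-4-methyl-1-(propan-2-yl)-2-oxabicyclo[2.2.1]heptan-3-one; 14 ethenylmagnesium bromide
Product: 16 1-[(1S,2S,3S)-3-hydroxy-2-[(1S)-1-hydroxy-3-methylbut-3-en-1-yl]-1-methyl-3-(propan-2-yl)cyclopentyl]prop-2-en-1-one, via Weinreb amide 15 (not isolated)
Conditions: MeNH(OMe)·HCl, i-PrMgCl, THF, −20 °C; then CH2=CHMgBr, −20 to 0 °C; inverse quench into cold 1 M HCl
Reagents that add atoms: N,O-dimethylhydroxylamine hydrochloride, CNOC.Cl (its atoms stay only in 15)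
Why: Magnesium amide aminolysis of the strained lactone followed by Grignard addition to the Weinreb amide (stable chelate, no over-addition) gives the vinyl ketone and releases the tertiary C3 hydroxyl with its configuration unchanged.

Step 10
Reactants: 16 1-[(1S,2S,3S)-3-hydroxy-2-[(1S)-1-hydroxy-3-methylbut-3-en-1-yl]-1-methyl-3-(propan-2-yl)cyclopentyl]prop-2-en-1-one
Product: 17 (1S,3aS,8S,8aS)-1,8-dihydroxy-3a,6-dimethyl-1-(propan-2-yl)-1,2,3,7,8,8a-hexahydroazulen-4(3aH)-one
Conditions: (H2IMes)Cl2Ru=CH(C6H4-2-O-i-Pr) (second-generation Hoveyda–Grubbs catalyst, 5 mol%), toluene, 80 °C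
Reagents that add atoms: none
Why: Ring-closing metathesis between the vinyl ketone and the 1,1-disubstituted alkene closes the seven-membered ring as the trisubstituted enone, and the trans ring fusion follows from the trans arrangement of the two arms on the cyclopentane.

Step 11
Reactants: 17 (1S,3aS,8S,8aS)-1,8-dihydroxy-3a,6-dimethyl-1-(propan-2-yl)-1,2,3,7,8,8a-hexahydroazulen-4(3aH)-one; 18 4-[(tert-butyldimethylsilyl)oxy]benzoic acid
Product: 19 (3S,3aS,4S,8aS)-3-hydroxy-6,8a-dimethyl-8-oxo-3-(propan-2-yl)-1,2,3,3a,4,5,8,8a-octahydroazulen-4-yl 4-[(tert-butyldimethylsilyl)oxy]benzoate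
Conditions: DCC, DMAP, CH2Cl2, 0 °C to rt
Reagents that add atoms: none
Why: Steglich esterification acylates the secondary C4 hydroxyl selectively over the tertiary C3 hydroxyl, with retention at C4.

Step 12
Reactants: 19 (3S,3aS,4S,8aS)-3-hydroxy-6,8a-dimethyl-8-oxo-3-(propan-2-yl)-1,2,3,3a,4,5,8,8a-octahydroazulen-4-yl 4-[(tert-butyldimethylsilyl)oxy]benzoate
Product: 20 (3S,3aS,4S,8S,8aS)-3,8-dihydroxy-6,8a-dimethyl-3-(propan-2-yl)-1,2,3,3a,4,5,8,8a-octahydroazulen-4-yl 4-[(tert-butyldimethylsilyl)oxy]benzoate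
Conditions: NaBH4, CeCl3·7H2O, MeOH, −78 °C
Reagents that add atoms: none
Why: Luche 1,2-reduction of the enone, with hydride expected to add anti to the axial angular methyl group and give the allylic alcohol cis to that methyl (8S).

Step 13
Reactants: 20 (3S,3aS,4S,8S,8aS)-3,8-dihydroxy-6,8a-dimethyl-3-(propan-2-yl)-1,2,3,3a,4,5,8,8a-octahydroazulen-4-yl 4-[(tert-butyldimethylsilyl)oxy]benzoate; 21 (2E)-2-methylbut-2-enoic acid (tiglic acid)
Product: 22 (3S,3aS,4S,8R,8aS)-3-hydroxy-6,8a-dimethyl-8-{[(2E)-2-methylbut-2-enoyl]oxy}-3-(propan-2-yl)-1,2,3,3a,4,5,8,8a-octahydroazulen-4-yl 4-[(tert-butyldimethylsilyl)oxy]benzoate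
Conditions: PPh3, DIAD, toluene, 0 °C to rt
Reagents that add atoms: none
Why: Mitsunobu esterification with SN2 inversion at the allylic C8, the carboxylate entering on the face anti to the angular methyl, gives the 8R tiglate while the tertiary alcohol stays inert.

Step 14
Reactants: 22 (3S,3aS,4S,8R,8aS)-3-hydroxy-6,8a-dimethyl-8-{[(2E)-2-methylbut-2-enoyl]oxy}-3-(propan-2-yl)-1,2,3,3a,4,5,8,8a-octahydroazulen-4-yl 4-[(tert-butyldimethylsilyl)oxy]benzoate
Product: 23 (3S,3aS,4S,8R,8aS)-3-hydroxy-6,8a-dimethyl-8-{[(2E)-2-methylbut-2-enoyl]oxy}-3-(propan-2-yl)-1,2,3,3a,4,5,8,8a-octahydroazulen-4-yl 4-hydroxybenzoate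
Conditions: Bu4NF, AcOH, THF, 0 °C
Reagents that add atoms: none
Why: Buffered fluoride desilylation cleaves the aryl silyl ether selectively and leaves both esters and the tertiary alcohol intact.

**Compound list**

1 | 3-methylbut-1-yne | CC(C)C#C | starting material
2 | ethene | C=C | starting material
3 | 2-(propan-2-yl)buta-1,3-diene | CC(C)C(=C)C=C | intermediate
4 | 2-methylprop-2-enal | CC(=C)C=O | starting material
5 | (1S)-1-methyl-4-(propan-2-yl)cyclohex-3-ene-1-carbaldehyde | O=C[C@]1(C)CC=C(C(C)C)CC1 | intermediate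
6 | (1S)-1-methyl-4-(propan-2-yl)cyclohex-3-ene-1-carboxylic acid | OC(=O)[C@]1(C)CC=C(C(C)C)CC1 | intermediate
7 | methyl (1S)-1-methyl-4-(propan-2-yl)cyclohex-3-ene-1-carboxylate | COC(=O)[C@]1(C)CC=C(C(C)C)CC1 | intermediate
8 | methyl (2S)-2,6-dimethyl-5-oxo-2-(2-oxoethyl)heptanoate | COC(=O)[C@](C)(CC=O)CCC(=O)C(C)C | intermediate
9 | methyl (1S)-2-formyl-1-methyl-3-(propan-2-yl)cyclopent-2-ene-1-carboxylate | COC(=O)[C@@]1(C)CCC(C(C)C)=C1C=O | intermediate
10 | 4,4,5,5-tetramethyl-2-(2-methylprop-2-en-1-yl)-1,3,2-dioxaborolane | CC(=C)CB1OC(C)(C)C(C)(C)O1 | starting material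
11 | methyl (1S)-2-[(1S)-1-hydroxy-3-methylbut-3-en-1-yl]-1-methyl-3-(propan-2-yl)cyclopent-2-ene-1-carboxylate | COC(=O)[C@@]1(C)CCC(C(C)C)=C1[C@@H](O)CC(C)=C | intermediate
12 | (1S)-2-[(1S)-1-hydroxy-3-methylbut-3-en-1-yl]-1-methyl-3-(propan-2-yl)cyclopent-2-ene-1-carboxylic acid | OC(=O)[C@@]1(C)CCC(C(C)C)=C1[C@@H](O)CC(C)=C | intermediate
13 | (1S,4S,7S)-7-[(1S)-1-hydroxy-3-methylbut-3-en-1-yl]-4-methyl-1-(propan-2-yl)-2-oxabicyclo[2.2.1]heptan-3-one | O=C1O[C@]2(C(C)C)CC[C@@]1(C)[C@H]2[C@@H](O)CC(C)=C | intermediate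
14 | ethenylmagnesium bromide | C=C[Mg]Br | starting material
15 | (1S,2S,3S)-3-hydroxy-2-[(1S)-1-hydroxy-3-methylbut-3-en-1-yl]-N-methoxy-N,1-dimethyl-3-(propan-2-yl)cyclopentane-1-carboxamide | CON(C)C(=O)[C@@]1(C)CC[C@](O)(C(C)C)[C@@H]1[C@@H](O)CC(C)=C | intermediate
16 | 1-[(1S,2S,3S)-3-hydroxy-2-[(1S)-1-hydroxy-3-methylbut-3-en-1-yl]-1-methyl-3-(propan-2-yl)cyclopentyl]prop-2-en-1-one | C=CC(=O)[C@@]1(C)CC[C@](O)(C(C)C)[C@@H]1[C@@H](O)CC(C)=C | intermediate
17 | (1S,3aS,8S,8aS)-1,8-dihydroxy-3a,6-dimethyl-1-(propan-2-yl)-1,2,3,7,8,8a-hexahydroazulen-4(3aH)-one | O=C1C=C(C)C[C@H](O)[C@@H]2[C@]1(C)CC[C@]2(O)C(C)C | intermediate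
18 | 4-[(tert-butyldimethylsilyl)oxy]benzoic acid | CC(C)(C)[Si](C)(C)Oc1ccc(cc1)C(O)=O | starting material
19 | (3S,3aS,4S,8aS)-3-hydroxy-6,8a-dimethyl-8-oxo-3-(propan-2-yl)-1,2,3,3a,4,5,8,8a-octahydroazulen-4-yl 4-[(tert-butyldimethylsilyl)oxy]benzoate | O=C1C=C(C)C[C@H](OC(=O)c2ccc(O[Si](C)(C)C(C)(C)C)cc2)[C@@H]2[C@]1(C)CC[C@]2(O)C(C)C | intermediate
20 | (3S,3aS,4S,8S,8aS)-3,8-dihydroxy-6,8a-dimethyl-3-(propan-2-yl)-1,2,3,3a,4,5,8,8a-octahydroazulen-4-yl 4-[(tert-butyldimethylsilyl)oxy]benzoate | O[C@H]1C=C(C)C[C@H](OC(=O)c2ccc(O[Si](C)(C)C(C)(C)C)cc2)[C@@H]2[C@]1(C)CC[C@]2(O)C(C)C | intermediate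
21 | (2E)-2-methylbut-2-enoic acid | C/C=C(\C)C(O)=O | starting material
22 | (3S,3aS,4S,8R,8aS)-3-hydroxy-6,8a-dimethyl-8-{[(2E)-2-methylbut-2-enoyl]oxy}-3-(propan-2-yl)-1,2,3,3a,4,5,8,8a-octahydroazulen-4-yl 4-[(tert-butyldimethylsilyl)oxy]benzoate | C/C=C(\C)C(=O)O[C@@H]1C=C(C)C[C@H](OC(=O)c2ccc(O[Si](C)(C)C(C)(C)C)cc2)[C@@H]2[C@]1(C)CC[C@]2(O)C(C)C | intermediate
23 | (3S,3aS,4S,8R,8aS)-3-hydroxy-6,8a-dimethyl-8-{[(2E)-2-methylbut-2-enoyl]oxy}-3-(propan-2-yl)-1,2,3,3a,4,5,8,8a-octahydroazulen-4-yl 4-hydroxybenzoate | C/C=C(\C)C(=O)O[C@@H]1C=C(C)C[C@H](OC(=O)c2ccc(O)cc2)[C@@H]2[C@]1(C)CC[C@]2(O)C(C)C | target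

**Step count and risks**

Total steps: 14. Longest linear sequence: 14 (fully linear from 3-methylbut-1-yne). The route has not been run; the sense of induction in steps 2 and 6 and the face selectivities in steps 8 and 12 are predictions from standard models.

The three steps most likely to fail:

Step 6, allylboration of the very hindered tetrasubstituted enal. It may be slow or poorly selective. Fallback, setting out from 9: a Barbier addition with 3-bromo-2-methylprop-1-ene and zinc dust in THF/aq. NH4Cl gives methyl (1S)-2-(1-hydroxy-3-methylbut-3-en-1-yl)-1-methyl-3-(propan-2-yl)cyclopent-2-ene-1-carboxylate F1 as a mixture of carbinol epimers. Oxidation with MnO2 in CH2Cl2 gives the dienone methyl (1S)-1-methyl-2-(3-methylbut-3-enoyl)-3-(propan-2-yl)cyclopent-2-ene-1-carboxylate F2. Reduction with (R)-2-methyl-CBS-oxazaborolidine and catecholborane (cyclopentenyl as the large group) then sets the (S)-carbinol by ketone reduction instead of allylation and comes back to the route at 11.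

Step 8, the proposed new hydrolactonisation. Possible failures are decarboxylation or allylic oxidation of the radical cation, closure of acid 12 to a fused lactone with the C4 hydroxyl before irradiation, and poor face selectivity in the hydrogen-atom transfer. Fallback with known chemistry, setting out from 12: iodolactonisation (I2, NaHCO3, MeCN/H2O, 0 °C) closes the carboxylate on C3 anti to the iodonium ion and gives (1S,4R,7S)-7-[(1S)-1-hydroxy-3-methylbut-3-en-1-yl]-7-iodo-4-methyl-1-(propan-2-yl)-2-oxabicyclo[2.2.1]heptan-3-one F3. Radical deiodination with Bu3SnH and AIBN in benzene at 80 °C delivers hydrogen to the planar C3a radical from the lactone face and comes back to the route at 13.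

Step 13, Mitsunobu inversion at an allylic carbinol next to a quaternary carbon. Elimination, SN2' attack or retention through an ion pair are possible, and the outcome also depends on the face selectivity assumed in step 12. Fallback, setting out from 19: reagent-controlled reduction with (S)-2-methyl-CBS-oxazaborolidine and BH3·SMe2 (quaternary C8a as the large group) gives the 8R alcohol directly, (3S,3aS,4S,8R,8aS)-3,8-dihydroxy-6,8a-dimethyl-3-(propan-2-yl)-1,2,3,3a,4,5,8,8a-octahydroazulen-4-yl 4-[(tert-butyldimethylsilyl)oxy]benzoate F4. Esterification with retention using 21, DCC and DMAP comes back to the route at 22.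

**Further compounds**

F1 | step 6 | methyl (1S)-2-(1-hydroxy-3-methylbut-3-en-1-yl)-1-methyl-3-(propan-2-yl)cyclopent-2-ene-1-carboxylate (carbinol epimers) | COC(=O)[C@@]1(C)CCC(C(C)C)=C1C(O)CC(C)=C
F2 | step 6 | methyl (1S)-1-methyl-2-(3-methylbut-3-enoyl)-3-(propan-2-yl)cyclopent-2-ene-1-carboxylate | COC(=O)[C@@]1(C)CCC(C(C)C)=C1C(=O)CC(C)=C
F3 | step 8 | (1S,4R,7S)-7-[(1S)-1-hydroxy-3-methylbut-3-en-1-yl]-7-iodo-4-methyl-1-(propan-2-yl)-2-oxabicyclo[2.2.1]heptan-3-one | O=C1O[C@]2(C(C)C)CC[C@@]1(C)[C@]2(I)[C@@H](O)CC(C)=C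
F4 | step 13 | (3S,3aS,4S,8R,8aS)-3,8-dihydroxy-6,8a-dimethyl-3-(propan-2-yl)-1,2,3,3a,4,5,8,8a-octahydroazulen-4-yl 4-[(tert-butyldimethylsilyl)oxy]benzoate | O[C@@H]1C=C(C)C[C@H](OC(=O)c2ccc(O[Si](C)(C)C(C)(C)C)cc2)[C@@H]2[C@]1(C)CC[C@]2(O)C(C)C
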